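**Strategy**

The seven-membered ring (C5–C6–C7–C8–C9–C10–C11, longipinane numbering) is treated as a cyclohexene plus one carbon. A catalytic asymmetric, endo-selective Diels–Alder reaction joins the unsubstituted enone bond (C5=C11) of a quinone monoketal, which already is the enone ring C1–C4/C5/C11, to the acyclic 2-silyloxy diene C6=C7–C9(OSi)=C10. It creates C5–C6 and C10–C11 and the C6 quaternary centre in one operation. C8 is then inserted between C7 and C9 (siloxycyclopropane, FeCl3), the cyclobutane is closed by alkylation of the C10 enolate at C4, and the C7/C9 oxygens are drawn from the resulting enone.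

Key step: step 5

Remarks
- Numbering: the longipinane numbering of the target is used for all intermediates. C1 is the ring carbonyl carbon, C2=C3(Me) the olefin, C4 and C11 the bridgeheads, C5 and C10 the other cyclobutane carbons, C6 bears Me and CH2O (this CH2 is called C15), C7 bears OAc, C9 bears OAng.
- Assumption: the (R)-BINOL-derived titanium catalyst is taken to select the enantiotopic face of 2 that leads to 8; if the opposite sense is found, (S)-BINOL is used.
- Assumption: 1 and 3 are taken as catalogue chemicals.

**Route**

Step 1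
Reactants: 1 4-methoxy-2-methylphenol
Product: 2 4,4-dimethoxy-2-methylcyclohexa-2,5-dien-1-one
Conditions: PhI(OAc)2, MeOH, 0 °C
Reagents that add atoms: methanol, CO
Why: Hypervalent-iodine oxidative dearomatization of a para-alkoxyphenol in methanol traps the phenoxonium ion at C4 as the dimethyl ketal (quinone monoketal formation), which leaves a single activating carbonyl (future C4) and masks the future C1 ketone; no stereocentre is formed.

Step 2
Reactants: 3 4-methylfuran-2(5H)-one
Product: 5 (Z)-4-[(tert-butyldimethylsilyl)oxy]-N-methoxy-N,3-dimethylbut-2-enamide, via hydroxy amide 4 (not isolated)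
Conditions: MeNH(OMe)·HCl, AlMe3, CH2Cl2, 0 °C to rt; then TBSCl, imidazole, DMF, 0 °C
Reagents that add atoms: N,O-dimethylhydroxylamine hydrochloride, CNOC.Cl; tert-butyldimethylsilyl chloride, CC(C)(C)[Si](C)(C)Cl
Why: Weinreb aminolysis of the butenolide by the aluminium amide opens the ring with the Z olefin intact (CH2O and carbonyl were cis in the ring), and immediate silylation of the primary alcohol prevents relactonization.

Step 3
Reactants: 5 (Z)-4-[(tert-butyldimethylsilyl)oxy]-N-methoxy-N,3-dimethylbut-2-enamide
Product: 6 (Z)-6-[(tert-butyldimethylsilyl)oxy]-5-methylhex-4-en-3-one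
Conditions: EtMgBr, THF, 0 °C
Reagents that add atoms: ethylmagnesium bromide, CC[Mg]Br
Why: Weinreb ketone synthesis, in which the chelated tetrahedral intermediate stops the Grignard addition at the ketone stage and the hindered Z-trisubstituted olefin is not attacked.

Step 4
Reactants: 6 (Z)-6-[(tert-butyldimethylsilyl)oxy]-5-methylhex-4-en-3-one
Product: 7 (2Z,4Z)-6-[(tert-butyldimethylsilyl)oxy]-5-methyl-3-[(trimethylsilyl)oxy]hexa-2,4-diene
Conditions: KN(SiMe3)2, THF, −78 °C; TMSCl
Reagents that add atoms: chlorotrimethylsilane, C[Si](C)(C)Cl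
Why: Kinetic alpha-prime enolization of the enone and O-silylation (silyl enol ether formation) should give the cross-conjugated 2-silyloxy diene, the potassium enolate of an ethyl ketone forming mainly with Z geometry so that the future 10-methyl is an outside substituent.

Step 5
Reactants: 2 4,4-dimethoxy-2-methylcyclohexa-2,5-dien-1-one; 7 (2Z,4Z)-6-[(tert-butyldimethylsilyl)oxy]-5-methyl-3-[(trimethylsilyl)oxy]hexa-2,4-diene
Product: 8 cis-fused endo cycloadduct, 8-{[(tert-butyldimethylsilyl)oxy]methyl}-4,4-dimethoxy-2,5,8-trimethyl-6-[(trimethylsilyl)oxy]-4a,5,8,8a-tetrahydronaphthalen-1(4H)-one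
Conditions: (R)-BINOL (20 mol%), TiCl2(OiPr)2 (20 mol%), 4 Å MS, toluene, 0 °C to rt
Reagents that add atoms: none
Why: Normal-electron-demand [4+2] cycloaddition in which the HOMO of the 2-silyloxy diene 7 and the LUMO of the titanium-bound enone of 2 combine in a concerted, asynchronous transition state (C10–C11 bonding ahead of C5–C6); the closest known reaction type is the BINOL–titanium-catalysed enantioselective Diels–Alder reaction of 1,4-quinone monoketals with 2-silyloxy dienes. One ring is closed, the cyclohexene C5–C6–C7–C9–C10–C11 (the seven-membered ring minus C8), by intermolecular suprafacial–suprafacial [4+2] annulation onto the existing six-membered ring. The cis relation of H5 and H11 follows from the Z ring dienophile, the C6 quaternary centre is set by endo approach together with the diene geometry (outside methyl ends cis to C4, inside CH2OTBS trans), C10 is set likewise but is re-set in step 10, and the absolute configuration comes from the face of 2 left open by the chiral titanium BINOLate. Regioselectivity is required and is secured electronically: the nucleophilic diene terminus C10 (alpha to the silyloxy carbon) bonds to the enone beta carbon C11, the monoketal leaves only one activating carbonyl and the 2-methyl group protects the other enone bond. Endo selectivity rests on secondary overlap with the C4 carbonyl, and molecular sieves with low temperature should limit Lewis-acid loss of the silyl enol ether.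

Step 6
Reactants: 8 endo cycloadduct
Product: 9 siloxycyclopropane, the 6,7-methano derivative of 8 with the CH2 on the face of H4a/H8a
Conditions: Et2Zn, CH2I2, CH2Cl2, 0 °C
Reagents that add atoms: diiodomethane, ICI
Why: Simmons–Smith cyclopropanation, the electrophilic zinc carbenoid adding only to the electron-rich silyl enol ether from the convex face; the two new stereocentres are inconsequential because step 8 destroys them.

Step 7
Reactants: 9 siloxycyclopropane
Product: 10 allylic alcohol, C4–OH on the concave face (cis to the C5–C6 bond)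
Conditions: iBu2AlH, CH2Cl2, −78 °C
Reagents that add atoms: none
Why: 1,2-Hydride reduction of the enone, hydride being delivered to the convex face (the face of H5/H11, away from the other ring), which should place the new C4 hydroxyl on the concave face.

Step 8
Reactants: 10 allylic alcohol
Product: 12 cis-fused cycloheptenone alcohol, 9-{[(tert-butyldimethylsilyl)oxy]methyl}-1-hydroxy-4,4-dimethoxy-2,5,9-trimethyl-1,4,4a,5,9,9a-hexahydro-6H-benzo[7]annulen-6-one, via beta-chloro ketone 11 (not isolated)
Conditions: FeCl3, pyridine, DMF, 0 °C; then NaOAc, MeOH, 60 °C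
Reagents that add atoms: none
Why: Ito–Saegusa ring expansion, in which one-electron oxidation of the siloxycyclopropane gives an oxy radical that cleaves the internal bond to the ring-enlarged beta-keto radical, chlorine transfer gives the beta-chloro ketone and acetate-mediated dehydrochlorination gives the enone with C8 inserted between C7 and C9; no retained stereocentre is touched.

Step 9
Reactants: 12 cycloheptenone alcohol
Product: 13 allylic bromide with inverted C4 (Br on the convex face, cis to H5)
Conditions: CBr4, PPh3, 2,6-lutidine, CH2Cl2, −20 °C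
Reagents that add atoms: tetrabromomethane, BrC(Br)(Br)Br
Why: Appel bromination, bromide displacing the alkoxyphosphonium ion by SN2 from the open convex face, so C4 is inverted and the leaving group lies anti to the direction from which C10 must attack.

Step 10
Reactants: 13 allylic bromide
Product: 14 tricyclic enone, 15-[(tert-butyldimethylsilyl)oxy]-1,1-dimethoxylongipina-2,7-dien-9-one
Conditions: KN(SiMe3)2, THF, −78 to 0 °C
Reagents that add atoms: none
Why: Intramolecular enolate alkylation (4-exo-tet, the classical closure of bicyclo[3.1.1]heptanes): only C10 can be deprotonated (C8 is vinylic, C6 is quaternary), the cross-conjugated dienolate displaces the C4 bromide with inversion, O-alkylation would give a bridgehead enol ether, and the C10 quaternary centre is fixed by the geometry of the closure (new bond towards C4, methyl on the other face).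

Step 11
Reactants: 14 tricyclic enone
Product: 15 7,8-epoxy ketone, epoxide oxygen on the face of the 6-methyl group
Conditions: H2O2 (30%), NaOH, MeOH, 0 °C
Reagents that add atoms: hydrogen peroxide, OO
Why: Weitz–Scheffer nucleophilic epoxidation is selective for the electron-poor enone olefin, and hydroperoxide is expected to add to C7 from the side of the smaller C6 substituent (methyl, anti to CH2OTBS), which sets the C7–O configuration.

Step 12
Reactants: 15 7,8-epoxy ketone
Product: 16 beta-hydroxy ketone, 15-[(tert-butyldimethylsilyl)oxy]-7-hydroxy-1,1-dimethoxylongipin-2-en-9-one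
Conditions: SmI2, THF/MeOH, −90 °C
Reagents that add atoms: none
Why: SmI2 reduction of an alpha,beta-epoxy ketone cleaves only the C8–O bond through the ketyl and samarium enolate, so the C7 carbinol configuration is retained.

Step 13
Reactants: 16 beta-hydroxy ketone
Product: 17 7-acetoxy-15-[(tert-butyldimethylsilyl)oxy]-1,1-dimethoxylongipin-2-en-9-ol (7,9-trans)
Conditions: CH3CHO (excess), SmI2 (30 mol%), THF, −10 °C
Reagents that add atoms: acetaldehyde, CC=O
Why: Evans–Tishchenko reduction, the samarium-bound hemiacetal of acetaldehyde on O7 delivering hydride intramolecularly to C9 on the face of the C7 oxygen, which should give the anti (trans) 1,3-diol with the acetate directly on O7 and the C9 hydroxyl free.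

Step 14
Reactants: 17 hydroxy acetate
Product: 18 7-acetoxy-9,15-dihydroxylongipin-2-en-1-one
Conditions: 1 M HCl, THF, rt
Reagents that add atoms: water, O
Why: Acid hydrolysis of the allylic dimethyl ketal to the conjugated C1 ketone together with cleavage of the primary silyl ether (acetal hydrolysis and desilylation), the secondary acetate being stable to these conditions.

Step 15
Reactants: 18 7-acetoxy-9,15-dihydroxylongipin-2-en-1-one
Product: 19 target, 7-acetoxy-9,15-bis(angeloyloxy)longipin-2-en-1-one (CNP0364726.1)
Conditions: angelic acid, 2,4,6-Cl3C6H2COCl, Et3N, toluene, rt; then 18, 80 °C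
Reagents that add atoms: angelic acid, C/C=C(/C)C(=O)O
Why: Mixed-anhydride (Yamaguchi-type) esterification run without DMAP should acylate the primary and the hindered secondary hydroxyl with retention of the Z geometry, the fast acylation of the primary alcohol also forestalling acetyl migration from O7.

**Compound list**

1 | 4-methoxy-2-methylphenol | COc1ccc(O)c(C)c1 | starting material
2 | 4,4-dimethoxy-2-methylcyclohexa-2,5-dien-1-one | COC1(OC)C=CC(=O)C(C)=C1 | intermediate
3 | 4-methylfuran-2(5H)-one | CC1=CC(=O)OC1 | starting material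
4 | (Z)-4-hydroxy-N-methoxy-N,3-dimethylbut-2-enamide (not isolated) | CON(C)C(=O)/C=C(/C)CO | intermediate
5 | (Z)-4-[(tert-butyldimethylsilyl)oxy]-N-methoxy-N,3-dimethylbut-2-enamide | CON(C)C(=O)/C=C(/C)CO[Si](C)(C)C(C)(C)C | intermediate
6 | (Z)-6-[(tert-butyldimethylsilyl)oxy]-5-methylhex-4-en-3-one | CCC(=O)/C=C(/C)CO[Si](C)(C)C(C)(C)C | intermediate
7 | (2Z,4Z)-6-[(tert-butyldimethylsilyl)oxy]-5-methyl-3-[(trimethylsilyl)oxy]hexa-2,4-diene | C/C=C(\O[Si](C)(C)C)/C=C(/C)CO[Si](C)(C)C(C)(C)C | intermediate
8 | endo cycloadduct, cis-fused 8-(TBSOCH2)-4,4-dimethoxy-2,5,8-trimethyl-6-(TMSO)-4a,5,8,8a-tetrahydronaphthalen-1(4H)-one; H4a/H8a cis, 5-Me and 8-Me on the opposite face | CC(C)(C)[Si](C)(C)OC[C@@]1(C)C=C(O[Si](C)(C)C)[C@H](C)[C@H]2[C@@H]1C(=O)C(C)=CC2(OC)OC | intermediate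
9 | siloxycyclopropane, 6,7-methano derivative of 8 (CH2 on the face of H4a/H8a) | CC(C)(C)[Si](C)(C)OC[C@@]1(C)[C@H]3C[C@@]3(O[Si](C)(C)C)[C@H](C)[C@H]2[C@@H]1C(=O)C(C)=CC2(OC)OC | intermediate
10 | allylic alcohol of 9, C4–OH (naphthalene C1) cis to the C8a–C8 bond | CC(C)(C)[Si](C)(C)OC[C@@]1(C)[C@H]3C[C@@]3(O[Si](C)(C)C)[C@H](C)[C@H]2[C@@H]1[C@@H](O)C(C)=CC2(OC)OC | intermediate
11 | beta-chloro ketone, 8-chloro-1-hydroxy-4,4-dimethoxy-2,5,9-trimethyl-9-(TBSOCH2)-octahydro-6H-benzo[7]annulen-6-one, both C8 epimers (not isolated) | CC(C)(C)[Si](C)(C)OC[C@@]1(C)C(Cl)CC(=O)[C@H](C)[C@H]2[C@@H]1[C@@H](O)C(C)=CC2(OC)OC | intermediate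
12 | cis-fused 9-(TBSOCH2)-1-hydroxy-4,4-dimethoxy-2,5,9-trimethyl-1,4,4a,5,9,9a-hexahydro-6H-benzo[7]annulen-6-one (OH trans to H9a) | CC(C)(C)[Si](C)(C)OC[C@@]1(C)C=CC(=O)[C@H](C)[C@H]2[C@@H]1[C@@H](O)C(C)=CC2(OC)OC | intermediate
13 | 1-bromide of 12 with inverted C1 (Br cis to H9a) | CC(C)(C)[Si](C)(C)OC[C@@]1(C)C=CC(=O)[C@H](C)[C@H]2[C@@H]1[C@H](Br)C(C)=CC2(OC)OC | intermediate
14 | 15-(TBSO)-1,1-dimethoxylongipina-2,7-dien-9-one | CC(C)(C)[Si](C)(C)OC[C@]1(C)[C@@H]2[C@H]3C(OC)(OC)C=C(C)[C@@H]2[C@@]3(C)C(=O)C=C1 | intermediate
15 | 7,8-epoxide of 14, oxygen on the face of the 6-methyl group | CC(C)(C)[Si](C)(C)OC[C@]1(C)[C@@H]2[C@H]3C(OC)(OC)C=C(C)[C@@H]2[C@@]3(C)C(=O)[C@H]4O[C@@H]14 | intermediate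
16 | 15-(TBSO)-7-hydroxy-1,1-dimethoxylongipin-2-en-9-one | CC(C)(C)[Si](C)(C)OC[C@]1(C)[C@@H]2[C@H]3C(OC)(OC)C=C(C)[C@@H]2[C@@]3(C)C(=O)C[C@H]1O | intermediate
17 | 7-acetoxy-15-(TBSO)-1,1-dimethoxylongipin-2-en-9-ol (7,9-trans) | CC(C)(C)[Si](C)(C)OC[C@]1(C)[C@@H]2[C@H]3C(OC)(OC)C=C(C)[C@@H]2[C@@]3(C)[C@H](O)C[C@H]1OC(C)=O | intermediate
18 | 7-acetoxy-9,15-dihydroxylongipin-2-en-1-one | OC[C@]1(C)[C@@H]2[C@H]3C(=O)C=C(C)[C@@H]2[C@@]3(C)[C@H](O)C[C@H]1OC(C)=O | intermediate
19 | 7-acetoxy-9,15-bis(angeloyloxy)longipin-2-en-1-one (CNP0364726.1) | C/C=C(/C)C(=O)OC[C@]1(C)[C@@H]2[C@H]3C(=O)C=C(C)[C@@H]2[C@@]3(C)[C@H](OC(=O)/C(C)=C\C)C[C@H]1OC(C)=O | target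

**Step count**

Total step count: 15. Longest linear sequence: 14 steps (3 to 19, steps 2 to 15); the branch 1 to 2 (step 1) joins at step 5.

**Steps most likely to fail**

1. Step 5. The cycloaddition may be slow because the fully substituted diene terminus with an inward CH2OTBS group disfavours the s-cis conformer. The Lewis acid may also strip the silyl enol ether, and face selection by the catalyst may be incomplete. Fallback (resolution instead of asymmetric catalysis, sets out from 2 and 7, returns at 10): 2 and 7 are combined without Lewis acid (toluene, 110 °C, or 12 kbar), which should give the racemic endo adduct, that is 8 together with its mirror image ent-8 F1. Cyclopropanation as in step 6 gives 9 together with ent-9 F2. The mixture is then reduced with catecholborane and the Me-CBS oxazaborolidine enantiomer whose reagent-controlled hydride delivery matches the convex face of 9 (replacing iBu2AlH). 9 should give 10, while F2 reacts slowly and, where it does, gives the C4-epimeric alcohol of the mirror-image series F3, a diastereomer of 10 that chromatography removes.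

2. Step 10. E2 elimination or SN2′ attack may outrun the strained 4-exo-tet closure, and the allylic bromide may lose configurational purity before it cyclizes. Fallback (palladium-catalysed allylic alkylation instead of SN2, sets out from 12, returns at 14, bypasses 13): 12 is converted with ClCO2Me and pyridine into the allylic methyl carbonate F4. The ketone is deprotonated at C10 with LiN(SiMe3)2 (THF, −78 °C) and Pd(PPh3)4 (10 mol%) is added. Ionization anti to the concave carbonate puts palladium on the convex face and outer-sphere attack of the enolate anti to the metal closes the C4–C10 bond with net retention (intramolecular Tsuji–Trost alkylation), the ketal-flanked allyl terminus being the more hindered one.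

3. Step 15. Forced acylation of the hindered C9 hydroxyl may isomerize the angeloyl groups from Z to E (tiglate formation), and the acetyl group may migrate from O7 to O15 before the primary alcohol is acylated. Fallback (the Z olefins are built on the molecule instead of being carried in, sets out from 18, returns at 19): both hydroxyls of 18 are esterified with 2-[bis(2,2,2-trifluoroethoxy)phosphoryl]propanoic acid (EDC·HCl, DMAP, CH2Cl2) to the bis(phosphonopropionate) F5, a mixture of epimers at the two phosphonate-bearing carbons. Still–Gennari olefination with acetaldehyde (KN(SiMe3)2, 18-crown-6, THF, −78 °C) should then give both (Z)-2-methylbut-2-enoates directly.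

Further compounds
F1 | step 5 | ent-8, mirror image of cycloadduct 8 | CC(C)(C)[Si](C)(C)OC[C@]1(C)C=C(O[Si](C)(C)C)[C@@H](C)[C@@H]2[C@H]1C(=O)C(C)=CC2(OC)OC
F2 | step 5 | ent-9, mirror image of siloxycyclopropane 9 | CC(C)(C)[Si](C)(C)OC[C@]1(C)[C@@H]3C[C@]3(O[Si](C)(C)C)[C@@H](C)[C@@H]2[C@H]1C(=O)C(C)=CC2(OC)OC
F3 | step 5 | C4-epimeric allylic alcohol of the mirror-image series (reduction product of F2) | CC(C)(C)[Si](C)(C)OC[C@]1(C)[C@@H]3C[C@]3(O[Si](C)(C)C)[C@@H](C)[C@@H]2[C@H]1[C@@H](O)C(C)=CC2(OC)OC
F4 | step 10 | allylic methyl carbonate of 12 | CC(C)(C)[Si](C)(C)OC[C@@]1(C)C=CC(=O)[C@H](C)[C@H]2[C@@H]1[C@@H](OC(=O)OC)C(C)=CC2(OC)OC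
F5 | step 15 | 9,15-bis{2-[bis(2,2,2-trifluoroethoxy)phosphoryl]propanoate} of 18 | CC(P(=O)(OCC(F)(F)F)OCC(F)(F)F)C(=O)OC[C@]1(C)[C@@H]2[C@H]3C(=O)C=C(C)[C@@H]2[C@@]3(C)[C@H](OC(=O)C(C)P(=O)(OCC(F)(F)F)OCC(F)(F)F)C[C@H]1OC(C)=O
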